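**Retrosynthetic overview**
- Feature: ring C of unit 1 (the 5-hydroxy-7-methoxyflavone whose ring B holds the 4'-OH) and ring C of unit 2 (the 5,7-dihydroxy-4'-methoxyflavone tied through C8 to C3' of unit 1) are the same 4-pyranone. Each is finished by an O1–C2 enol ether bond beside a C2 aryl group, so both O1–C2 bonds are cut together, which leads back to one bis(2'-hydroxychalcone).
- The two enones are cut at Cα=Cβ (Claisen–Schmidt). The unit 2 enone comes from the biaryl methyl ketone and 4-methoxybenzaldehyde, and the unit 1 enone from the biaryl aldehyde and a 2'-hydroxy-4'-methoxyacetophenone.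
- The crowded C3'–C8 biaryl bond is made first, by Suzuki–Miyaura coupling of two small arenes: a 3-iodo-2-hydroxyacetophenone and an acetal-masked formylaryl boronate.
- Every phenol that is not to close a ring is a benzyl ether, including the second ortho oxygen of the unit 1 ketone ring. Unprotected 2',6'-dihydroxyacetophenones condense sluggishly and their chalcones drift to flavanones on handling, so each ketone ring carries exactly one free hydroxyl.
- Ring order: the four benzene rings are bought, both rings C are formed in one operation at the end, and a global debenzylation follows.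

Key step: step 11

Assumption: the target is drawn without configuration at the C3'–C8 biaryl axis, so the axis is treated as configurationally undefined. The route has no stereocentre to set; only the E geometry of the two enones is relevant, and it is consumed in step 11.

**Step 1**
Reactants: 1 2',4',6'-trihydroxyacetophenone
Product: 2 1-[2,4-bis(benzyloxy)-6-hydroxyphenyl]ethanone
Conditions: BnBr (2.1 equiv), K2CO3, acetone, reflux
Reagents that add atoms: benzyl bromide, BrCc1ccccc1
Why: Williamson ether synthesis in which the 4-OH and one ortho OH are alkylated, while the last ortho OH is locked in a hydrogen bond to the acetyl carbonyl and resists a limited amount of benzyl bromide.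

**Step 2**
Reactants: 2 1-[2,4-bis(benzyloxy)-6-hydroxyphenyl]ethanone
Product: 3 1-[4,6-bis(benzyloxy)-2-hydroxy-3-iodophenyl]ethanone
Conditions: NIS (1.05 equiv), TFA (cat.), CH2Cl2, 0 °C to rt
Reagents that add atoms: N-iodosuccinimide, O=C1CCC(=O)N1I
Why: Electrophilic aromatic iodination, which in 2-hydroxy-4,6-dialkoxyacetophenones goes to C3 (ortho to the free phenol and para to the 6-alkoxy group), with one equivalent of reagent holding back di-iodination.

**Step 3**
Reactants: 4 3-bromo-4-hydroxybenzaldehyde
Product: 5 4-(benzyloxy)-3-bromobenzaldehyde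
Conditions: BnBr, K2CO3, DMF, rt
Reagents that add atoms: benzyl bromide, BrCc1ccccc1
Why: Williamson ether synthesis on an acidic para-formyl phenol, with no competing nucleophilic site.

**Step 4**
Reactants: 5 4-(benzyloxy)-3-bromobenzaldehyde
Product: 6 2-[4-(benzyloxy)-3-bromophenyl]-1,3-dioxolane
Conditions: ethylene glycol, p-TsOH (cat.), toluene, reflux, Dean–Stark
Reagents that add atoms: ethylene glycol, OCCO
Why: Acid-catalysed acetalisation driven by azeotropic removal of water, which masks the aldehyde so that the later biaryl methyl ketone cannot condense with itself.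

**Step 5**
Reactants: 6 2-[4-(benzyloxy)-3-bromophenyl]-1,3-dioxolane
Product: 7 2-[2-(benzyloxy)-5-(1,3-dioxolan-2-yl)phenyl]-4,4,5,5-tetramethyl-1,3,2-dioxaborolane
Conditions: B2pin2, Pd(dppf)Cl2 (3 mol %), KOAc, 1,4-dioxane, 90 °C
Reagents that add atoms: bis(pinacolato)diboron, CC1(C)OB(OC1(C)C)B1OC(C)(C)C(C)(C)O1
Why: Miyaura borylation of an aryl bromide, in which the weak base KOAc avoids homocoupling and leaves the acetal and benzyl ether untouched.

**Step 6**
Reactants: 3 1-[4,6-bis(benzyloxy)-2-hydroxy-3-iodophenyl]ethanone; 7 2-[2-(benzyloxy)-5-(1,3-dioxolan-2-yl)phenyl]-4,4,5,5-tetramethyl-1,3,2-dioxaborolane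
Product: 8 biaryl ketone 1-[2',4,6-tris(benzyloxy)-5'-(1,3-dioxolan-2-yl)-2-hydroxybiphenyl-3-yl]ethanone
Conditions: Pd(OAc)2 (5 mol %), SPhos (10 mol %), K3PO4, toluene/H2O (10:1), 90 °C
Reagents that add atoms: none
Why: Suzuki–Miyaura coupling in which the aryl iodide adds readily to zerovalent palladium and the bulky electron-rich biarylphosphine is suited to a tri-ortho-substituted biaryl, while acetal, benzyl ethers, ketone and chelated phenol tolerate aqueous K3PO4.

**Step 7**
Reactants: 8 biaryl ketone; 9 4-methoxybenzaldehyde
Product: 10 chalcone acetal (E)-1-[2',4,6-tris(benzyloxy)-5'-(1,3-dioxolan-2-yl)-2-hydroxybiphenyl-3-yl]-3-(4-methoxyphenyl)prop-2-en-1-one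
Conditions: KOH (50% aq), EtOH/THF, rt; then AcOH to pH 6, 0 °C
Reagents that add atoms: none
Why: Claisen–Schmidt condensation (aldol addition, then E1cB dehydration to the E enone) in which the acetyl group is the only enolisable site and 9 the only free aldehyde, because the biaryl aldehyde is still an acetal.

**Step 8**
Reactants: 10 chalcone acetal
Product: 11 chalcone aldehyde 4-(benzyloxy)-3-{4,6-bis(benzyloxy)-2-hydroxy-3-[(E)-3-(4-methoxyphenyl)prop-2-enoyl]phenyl}benzaldehyde
Conditions: 1 M HCl, THF, rt
Reagents that add atoms: water, O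
Why: Acid hydrolysis of an aryl dioxolane whose oxocarbenium ion is stabilised by the para benzyloxy group, so mild acid suffices and the enone, phenol and benzyl ethers are kept.

**Step 9**
Reactants: 12 2',6'-dihydroxy-4'-methoxyacetophenone
Product: 13 1-[2-(benzyloxy)-6-hydroxy-4-methoxyphenyl]ethanone
Conditions: BnBr (1.05 equiv), K2CO3 (1.1 equiv), acetone, reflux
Reagents that add atoms: benzyl bromide, BrCc1ccccc1
Why: Williamson mono-etherification of two equivalent phenols, which stops after the first alkylation because the remaining OH becomes firmly chelated to the carbonyl group.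

**Step 10**
Reactants: 11 chalcone aldehyde; 13 1-[2-(benzyloxy)-6-hydroxy-4-methoxyphenyl]ethanone
Product: 14 tetra-O-benzyl bis(2'-hydroxychalcone), the biaryl carrying the (E)-3-(4-methoxyphenyl)propenoyl group on the 4,6-bis(benzyloxy)-2-hydroxyphenyl ring and the (E)-3-oxo-3-[2-(benzyloxy)-6-hydroxy-4-methoxyphenyl]prop-1-enyl group on the 2-(benzyloxy)phenyl ring
Conditions: 13 (1.05 equiv), KOH (50% aq), EtOH/THF, rt; then 1 M HCl, 0 °C
Reagents that add atoms: none
Why: Claisen–Schmidt condensation in which the aldehyde is by far the best electrophile, since the enone already present sits on a phenoxide-bearing, doubly ortho-substituted ketone ring and is deactivated towards conjugate addition.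

**Step 11**
Reactants: 14 tetra-O-benzyl bis(2'-hydroxychalcone)
Product: 16 5,4',5'',7''-tetra-O-benzylputraflavone, via tetra-O-benzyl bis-flavanone 15 (not isolated)
Conditions: I2 (20 mol %, i.e. 10 mol % per enone), DMSO, 130 °C
Reagents that add atoms: none
Why: Each free 2'-phenol adds to the β-carbon of its own enone (oxa-Michael addition) to give bis-flavanone 15, iodine then iodinates C3 of each flavanone through its enol, loss of HI installs C2=C3, and DMSO reoxidises HI to I2 (giving Me2S and water), so iodine is needed only catalytically. The closest known reaction is the I2/DMSO oxidative cyclisation of 2'-hydroxychalcones to flavones, which is also known for substrates holding two chalcone units. Ring C of unit 1 and ring C of unit 2 are each closed in the 6-endo-trig mode by forming O1–C2. The C2 and C2'' centres of 15 are transient and are erased by the dehydrogenation, so no stereocentre needs control and the product has none. Two selectivities are needed: closure of unit 2 through the oxygen beside the biaryl bond (8-aryl, not 6-aryl), secured because each ketone ring has one free hydroxyl and the other ortho oxygen is a benzyl ether, and flavone rather than aurone, secured because the oxa-Michael/α-iodination path never activates Cα ahead of C–O bond formation as a 5-exo closure would require. Catalytic iodine and fully etherified rings A should keep nuclear iodination and HI-induced debenzylation low.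

**Step 12**
Reactants: 16 5,4',5'',7''-tetra-O-benzylputraflavone
Product: 17 putraflavone
Conditions: BCl3 (8 equiv), pentamethylbenzene (12 equiv), CH2Cl2, −78 to −40 °C; then aq. work-up
Reagents that add atoms: none
Why: Lewis acid debenzylation with a non-basic cation scavenger (Friedel–Crafts capture of the benzyl cation), which cleaves the aryl benzyl ethers at low temperature, prevents C-benzylation of the electron-rich rings and spares the 7-OMe and 4'''-OMe groups, neither of which is peri to a carbonyl group.

**Compound list**
1 | 2',4',6'-trihydroxyacetophenone | CC(=O)c1c(O)cc(O)cc1O | starting material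
2 | 1-[2,4-bis(benzyloxy)-6-hydroxyphenyl]ethanone | CC(=O)c1c(O)cc(OCc2ccccc2)cc1OCc1ccccc1 | intermediate
3 | 1-[4,6-bis(benzyloxy)-2-hydroxy-3-iodophenyl]ethanone | CC(=O)c1c(O)c(I)c(OCc2ccccc2)cc1OCc1ccccc1 | intermediate
4 | 3-bromo-4-hydroxybenzaldehyde | O=Cc1ccc(O)c(Br)c1 | starting material
5 | 4-(benzyloxy)-3-bromobenzaldehyde | O=Cc1ccc(OCc2ccccc2)c(Br)c1 | intermediate
6 | 2-[4-(benzyloxy)-3-bromophenyl]-1,3-dioxolane | Brc1cc(C2OCCO2)ccc1OCc1ccccc1 | intermediate
7 | 2-[2-(benzyloxy)-5-(1,3-dioxolan-2-yl)phenyl]-4,4,5,5-tetramethyl-1,3,2-dioxaborolane | CC1(C)OB(c2cc(C3OCCO3)ccc2OCc2ccccc2)OC1(C)C | intermediate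
8 | biaryl ketone, 1-[2',4,6-tris(benzyloxy)-5'-(1,3-dioxolan-2-yl)-2-hydroxybiphenyl-3-yl]ethanone | CC(=O)c1c(O)c(-c2cc(C3OCCO3)ccc2OCc2ccccc2)c(OCc2ccccc2)cc1OCc1ccccc1 | intermediate
9 | 4-methoxybenzaldehyde | COc1ccc(C=O)cc1 | starting material
10 | chalcone acetal (E) | COc1ccc(/C=C/C(=O)c2c(O)c(-c3cc(C4OCCO4)ccc3OCc3ccccc3)c(OCc3ccccc3)cc2OCc2ccccc2)cc1 | intermediate
11 | chalcone aldehyde (E) | COc1ccc(/C=C/C(=O)c2c(O)c(-c3cc(C=O)ccc3OCc3ccccc3)c(OCc3ccccc3)cc2OCc2ccccc2)cc1 | intermediate
12 | 2',6'-dihydroxy-4'-methoxyacetophenone | CC(=O)c1c(O)cc(OC)cc1O | starting material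
13 | 1-[2-(benzyloxy)-6-hydroxy-4-methoxyphenyl]ethanone | CC(=O)c1c(O)cc(OC)cc1OCc1ccccc1 | intermediate
14 | tetra-O-benzyl bis(2'-hydroxychalcone) (E,E) | COc1ccc(/C=C/C(=O)c2c(O)c(-c3cc(/C=C/C(=O)c4c(O)cc(OC)cc4OCc4ccccc4)ccc3OCc3ccccc3)c(OCc3ccccc3)cc2OCc2ccccc2)cc1 | intermediate
15 | tetra-O-benzyl bis-flavanone (C2 and C2'' unassigned, mixture of diastereomers, both centres erased in the same step) | COc1ccc(C2CC(=O)c3c(OCc4ccccc4)cc(OCc4ccccc4)c(-c4cc(C5CC(=O)c6c(OCc7ccccc7)cc(OC)cc6O5)ccc4OCc4ccccc4)c3O2)cc1 | intermediate
16 | 5,4',5'',7''-tetra-O-benzylputraflavone | COc1ccc(-c2cc(=O)c3c(OCc4ccccc4)cc(OCc4ccccc4)c(-c4cc(-c5cc(=O)c6c(OCc7ccccc7)cc(OC)cc6o5)ccc4OCc4ccccc4)c3o2)cc1 | intermediate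
17 | putraflavone | COc1ccc(-c2cc(=O)c3c(O)cc(O)c(-c4cc(-c5cc(=O)c6c(O)cc(OC)cc6o5)ccc4O)c3o2)cc1 | target

**Total step count:** 12
**Longest linear sequence:** 9 (steps 3, 4, 5, 6, 7, 8, 10, 11, 12)

**Steps most likely to fail**

1. **Step 11.**
   - What may go wrong: the two closures may run at unequal rates, because the phenol of unit 2 is flanked by the biaryl bond. Prolonged heating could then let HI strip the ortho benzyl ether of unit 2 before ring closure, which opens closure through the wrong oxygen. It could also allow iodination of the electron-rich rings.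
   - Fallback: closure is separated from oxidation. Setting out from 14, NaOAc in refluxing EtOH isomerises both chalcones under non-acidic, iodine-free conditions to the bis-flavanone 15, which is now isolated. DDQ in refluxing 1,4-dioxane then dehydrogenates both C2–C3 bonds by hydride abstraction, and the route is rejoined at 16. This detour makes no compound outside the list (F0).

2. **Step 6.**
   - What may go wrong: oxidative addition into an iodide that is present as an electron-rich phenoxide, and transmetalation between two ortho-substituted partners, may both be slow, so that protodeboronation and hydrodeiodination take over.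
   - Fallback: the phenol is taken out of play.
     - Setting out from 3, MOMCl and iPr2NEt in CH2Cl2 give 1-[4,6-bis(benzyloxy)-3-iodo-2-(methoxymethoxy)phenyl]ethanone F1, a neutral iodide.
     - F1 is coupled with 7 to give the MOM-protected biaryl ketone F2.
     - Claisen–Schmidt condensation of F2 with 9 gives the MOM-protected chalcone acetal F3.
     - Aqueous HCl in THF/MeOH at 50 °C then removes the MOM group and the dioxolane in one operation, and the route is rejoined at 11.

3. **Step 10.**
   - What may go wrong: conjugate addition of the ketone enolate to the enone already present, retro-aldol scrambling of that enone, or poor solubility of the large aldehyde may erode the condensation. Premature flavanone formation would be harmless, since it lies on the path of step 11.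
   - Fallback: each enone is made on a monomer, so that no aldol reaction is run beside a finished chalcone, and the biaryl bond is formed last.
     - Setting out from 3 and 9, KOH/EtOH gives (E)-1-[4,6-bis(benzyloxy)-2-hydroxy-3-iodophenyl]-3-(4-methoxyphenyl)prop-2-en-1-one F4.
     - Setting out from 5 and 13, the same conditions give (E)-3-[4-(benzyloxy)-3-bromophenyl]-1-[2-(benzyloxy)-6-hydroxy-4-methoxyphenyl]prop-2-en-1-one F5.
     - Miyaura borylation of F5 gives the corresponding chalcone pinacol boronate F6.
     - Suzuki–Miyaura coupling of F4 with F6 (Pd(OAc)2, SPhos, K3PO4) rejoins the route at 14.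

**Further compounds**
F0 | step 11 | none | none
F1 | step 6 | 1-[4,6-bis(benzyloxy)-3-iodo-2-(methoxymethoxy)phenyl]ethanone | CC(=O)c1c(OCOC)c(I)c(OCc2ccccc2)cc1OCc1ccccc1
F2 | step 6 | MOM-protected biaryl ketone | CC(=O)c1c(OCOC)c(-c2cc(C3OCCO3)ccc2OCc2ccccc2)c(OCc2ccccc2)cc1OCc1ccccc1
F3 | step 6 | MOM-protected chalcone acetal (E) | COc1ccc(/C=C/C(=O)c2c(OCOC)c(-c3cc(C4OCCO4)ccc3OCc3ccccc3)c(OCc3ccccc3)cc2OCc2ccccc2)cc1
F4 | step 10 | (E)-1-[4,6-bis(benzyloxy)-2-hydroxy-3-iodophenyl]-3-(4-methoxyphenyl)prop-2-en-1-one | COc1ccc(/C=C/C(=O)c2c(O)c(I)c(OCc3ccccc3)cc2OCc2ccccc2)cc1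
F5 | step 10 | (E)-3-[4-(benzyloxy)-3-bromophenyl]-1-[2-(benzyloxy)-6-hydroxy-4-methoxyphenyl]prop-2-en-1-one | COc1cc(O)c(C(=O)/C=C/c2ccc(OCc3ccccc3)c(Br)c2)c(OCc2ccccc2)c1
F6 | step 10 | chalcone pinacol boronate (E) | COc1cc(O)c(C(=O)/C=C/c2ccc(OCc3ccccc3)c(B3OC(C)(C)C(C)(C)O3)c2)c(OCc2ccccc2)c1
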